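**Retrosynthetic overview**

1. Feature: in ring B (C5–C10) the hydroxyl O8 on C8 is β-axial and the ether oxygen O9 on C9 is α-axial, trans-diaxial across C8–C9, and O9 is also bonded to C13 in ring C (C9, C11, C12, C13, O9). This is the footprint of an 8α,9α-epoxide whose oxygen has alkylated C13 and whose C8 was opened from the β face.
2. Key disconnection: O9–C13 and C8–O8 are formed together from bis-epoxide 16 (7β-Boc-oxy, 8α,9α-epoxide, 13R,16-epoxide); the Boc carbonate ends as the 7β,8β-cyclic carbonate of 19.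
3. 16 is built from (+)-sclareolide (rings A and B): Δ8 C12 iodide 5, B-alkyl Suzuki coupling with 3-bromobut-3-en-1-ol (C12–C13), hydroxyl-directed asymmetric epoxidation (C13), C7 allylic oxidation, Luche reduction, Boc carbonate, α-face epoxidation.
4. Ring order: A/B from the chiral pool, then ring C and the carbonate ring in the cascade, then ring D by oxidative lactonisation of the C15/C16 diol; carbonate hydrolysis and C7 oxidation finish.
5. O15 is carried as a TBDPS ether so that no acyl carbonyl can compete for C13 and so that the 7,8-diol stays masked as the carbonate while ring D is closed.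

Key step: step 11

Assumption: the antipode of the bishydroxamic acid ligand in step 5 is chosen by the face model of this catalyst to give the 13R epoxide, and the configuration of 10 is confirmed before step 6.

**Route**

Step 1
Reactants: 1 (+)-sclareolide
Product: 3 methyl 13,14,15,16-tetranorlabd-8-en-12-oate, via unsaturated acid 2 (not isolated)
Conditions: conc. H2SO4, MeOH, reflux (equilibrating)
Reagents that add atoms: methanol, CO
Why: Acid-promoted alkyl–oxygen cleavage of the tertiary lactone gives the C8 cation, E1 loss of H9 under equilibrating conditions should favour the tetrasubstituted Δ8(9) olefin and Fischer esterification traps the acid, with C5 and C10 untouched and the minor Δ7 and Δ8(17) isomers removable on AgNO3-doped silica.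

Step 2
Reactants: 3 methyl 13,14,15,16-tetranorlabd-8-en-12-oate
Product: 4 13,14,15,16-tetranorlabd-8-en-12-ol
Conditions: LiAlH4, THF, 0 °C
Reagents that add atoms: none
Why: Hydride reduction of the ester with LiAlH4 leaves the isolated tetrasubstituted olefin untouched.

Step 3
Reactants: 4 13,14,15,16-tetranorlabd-8-en-12-ol
Product: 5 12-iodo-13,14,15,16-tetranorlabd-8-ene
Conditions: I2, PPh3, imidazole, CH2Cl2, 0 °C → rt
Reagents that add atoms: iodine, II
Why: Appel-type iodination (Garegg–Samuelsson conditions) displaces the primary alkoxyphosphonium group at C12 by iodide in an SN2 reaction under non-acidic conditions that should not isomerise the olefin.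

Step 4
Reactants: 5 12-iodo-13,14,15,16-tetranorlabd-8-ene; 6 3-bromobut-3-en-1-ol
Product: 9 labda-8,13(16)-dien-15-ol, via alkyllithium 7 (not isolated), via lithium borate 8 (not isolated)
Conditions: t-BuLi (2.1 equiv), Et2O, −78 °C; B-methoxy-9-BBN, THF, −78 °C → rt; then 6, PdCl2(dppf) (cat.), AsPh3 (cat.), aq K3PO4, DMF, rt
Reagents that add atoms: none
Why: Lithium–iodine exchange, capture of the alkyllithium by B-methoxy-9-BBN and B-alkyl Suzuki–Miyaura coupling of the resulting borate with the 2-bromo-1-alkene join C12 to C13, the aqueous phosphate conditions tolerating the free hydroxyl of 6.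

Step 5
Reactants: 9 labda-8,13(16)-dien-15-ol
Product: 10 (13R)-13,16-epoxylabd-8-en-15-ol
Conditions: Hf(OtBu)4 (cat.), chiral bishydroxamic acid ligand from trans-cyclohexane-1,2-diamine (cat.), cumene hydroperoxide, DMPU, 4 Å MS, toluene, 0 °C
Reagents that add atoms: cumene hydroperoxide, CC(C)(OO)c1ccccc1
Why: Hydroxyl-directed catalytic asymmetric epoxidation of a 3-substituted but-3-en-1-ol, in which the hafnium-bound alkoxide delivers the peroxide oxygen only to the neighbouring C13=C16 olefin (the remote Δ8 olefin has no directing group) and the ligand antipode fixes the face so that C13 is R.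

Step 6
Reactants: 10 (13R)-13,16-epoxylabd-8-en-15-ol
Product: 11 (13R)-15-(tert-butyldiphenylsilyloxy)-13,16-epoxylabd-8-ene
Conditions: TBDPSCl, imidazole, CH2Cl2, 0 °C → rt
Reagents that add atoms: tert-butyl(chloro)diphenylsilane, CC(C)(C)[Si](Cl)(c1ccccc1)c1ccccc1
Why: Silylation of the primary alcohol under mildly basic conditions gives a robust, non-participating ether and does not touch the epoxide.

Step 7
Reactants: 11 (13R)-15-(tert-butyldiphenylsilyloxy)-13,16-epoxylabd-8-ene
Product: 12 (13R)-15-(tert-butyldiphenylsilyloxy)-13,16-epoxylabd-8-en-7-one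
Conditions: CrO3, 3,5-dimethylpyrazole, CH2Cl2, −20 °C
Reagents that add atoms: chromium trioxide, O=[Cr](=O)=O
Why: Allylic C–H oxidation with the CrO3–3,5-dimethylpyrazole complex should attack the ring methylene C7, as is usual for labd-8-enes, in preference to the hindered C11 methylene and the C17 methyl, and gives the conjugated enone under non-acidic conditions that spare the epoxide and the silyl ether.

Step 8
Reactants: 12 (13R)-15-(tert-butyldiphenylsilyloxy)-13,16-epoxylabd-8-en-7-one
Product: 13 (13R)-15-(tert-butyldiphenylsilyloxy)-13,16-epoxylabd-8-en-7β-ol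
Conditions: NaBH4, CeCl3·7H2O, MeOH, −78 → −20 °C
Reagents that add atoms: none
Why: Luche 1,2-reduction of the enone, in which axial delivery of hydride to C7 from the α face should give the pseudo-equatorial 7β-alcohol.

Step 9
Reactants: 13 (13R)-15-(tert-butyldiphenylsilyloxy)-13,16-epoxylabd-8-en-7β-ol; 14 di-tert-butyl dicarbonate
Product: 15 (13R)-7β-(tert-butoxycarbonyloxy)-15-(tert-butyldiphenylsilyloxy)-13,16-epoxylabd-8-ene
Conditions: 1-methylimidazole, toluene, 0 °C → rt
Reagents that add atoms: none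
Why: Nucleophile-catalysed O-acylation of the secondary allylic alcohol by Boc2O gives the tert-butyl carbonate with retention at C7, the group that later screens the β face and delivers O8.

Step 10
Reactants: 15 (13R)-7β-(tert-butoxycarbonyloxy)-15-(tert-butyldiphenylsilyloxy)-13,16-epoxylabd-8-ene
Product: 16 (13R)-7β-(tert-butoxycarbonyloxy)-15-(tert-butyldiphenylsilyloxy)-8α,9α:13,16-diepoxylabdane
Conditions: mCPBA, NaHCO3, CH2Cl2, 0 °C
Reagents that add atoms: 3-chloroperbenzoic acid, OOC(=O)c1cccc(Cl)c1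
Why: Prilezhaev epoxidation of the electron-rich tetrasubstituted Δ8 olefin from the α face, away from the β-axial methyl C20 and the 7β-carbonate, sets C8 and C9 of the 8α,9α-epoxide, the bicarbonate buffer preventing premature acid-triggered opening.

Step 11
Reactants: 16 (13R)-7β-(tert-butoxycarbonyloxy)-15-(tert-butyldiphenylsilyloxy)-8α,9α:13,16-diepoxylabdane
Product: 19 (13S)-15-(tert-butyldiphenylsilyloxy)-9α,13-epoxy-16-hydroxylabdane-7β,8β-diyl carbonate, via epoxonium ion 17 (not isolated), via dioxolanylium ion 18 (not isolated)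
Conditions: BF3·OEt2 (0.3 equiv), CH2Cl2, −78 → −40 °C; aq NaHCO3
Reagents that add atoms: none
Why: Proposed new method: BF3 activation of the side-chain epoxide lets the ring-epoxide oxygen attack tertiary C13 with inversion to give spiro epoxonium ion 17, the carbonyl oxygen of the 7β-carbonate then opens 17 at C8 from the β face to give dioxolanylium ion 18, and loss of isobutene leaves the cyclic carbonate, while the other order of events (carbonate opening of the ring epoxide at C8, then attack of the freed 9α-oxygen on C13) leads to the same product. The closest known reaction type is the Lewis-acid epoxide-opening cascade of diepoxides through bicyclic epoxonium ions that is terminated by a tert-butyl carbonate, known for acyclic di- and trisubstituted epoxides but not with a ring-fused tetrasubstituted epoxide as the relay. Ring C (O9, C9, C11, C12, C13) closes 5-exo-tet at C13 and the carbonate ring (C7, O7, carbonyl carbon, O8, C8) closes 5-exo-tet at C8. C13 becomes S by stereospecific inversion of the reagent-set 13R epoxide, and C8 takes O8 on the β face by backside displacement of the α C8–O bond, C9 keeping its α oxygen. The step needs opening at C8 and not at C9 and an SN2-like, non-ionising opening at C13: the 7β-carbonate can reach only C8 and does so along the trans-diaxial trajectory, C9 is screened by quaternary C10, and fast five-membered neighbouring-group attack at low temperature in CH2Cl2 should outrun ionisation and hydride or methyl shifts.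

Step 12
Reactants: 19 (13S)-15-(tert-butyldiphenylsilyloxy)-9α,13-epoxy-16-hydroxylabdane-7β,8β-diyl carbonate
Product: 20 (13S)-9α,13-epoxy-15,16-dihydroxylabdane-7β,8β-diyl carbonate
Conditions: HF·pyridine, pyridine, THF, 0 °C → rt
Reagents that add atoms: none
Why: Fluoride cleavage of the silyl ether frees the C15 carbinol without touching the cyclic carbonate or the tertiary ether.

Step 13
Reactants: 20 (13S)-9α,13-epoxy-15,16-dihydroxylabdane-7β,8β-diyl carbonate
Product: 23 (13S)-7β,8β-carbonyldioxy-9α,13-epoxylabdan-15,16-olide, via hydroxy aldehyde 21 (not isolated), via lactol 22 (not isolated)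
Conditions: TEMPO (cat.), PhI(OAc)2, CH2Cl2, rt
Reagents that add atoms: none
Why: Oxoammonium-mediated oxidative lactonisation of the 1,4-diol, in which the less hindered C15 carbinol should be oxidised ahead of the neopentyl, β-oxygenated C16 carbinol, O16 captures the aldehyde as the lactol and this is oxidised on to the γ-lactone (carbonyl C15, ring oxygen on C16), while the carbonate keeps the 7,8-diol out of reach of glycol cleavage.

Step 14
Reactants: 23 (13S)-7β,8β-carbonyldioxy-9α,13-epoxylabdan-15,16-olide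
Product: 25 (13S)-9α,13-epoxy-7β,8β-dihydroxylabdan-15,16-olide, via lithium carboxylate 24 (not isolated)
Conditions: LiOH, THF–H2O, rt; then 1 M HCl to pH 2, rt
Reagents that add atoms: none
Why: Saponification cleaves the cyclic carbonate at its acyl carbon (O7 and O8 stay on the skeleton) and opens the lactone, and acidification re-closes the γ-lactone from the γ-hydroxy acid, no stereocentre being touched.

Step 15
Reactants: 25 (13S)-9α,13-epoxy-7β,8β-dihydroxylabdan-15,16-olide
Product: 26 (13S)-9α,13-epoxy-8β-hydroxy-7-oxolabdan-15,16-olide (CNP0208728.2)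
Conditions: IBX, DMSO, rt
Reagents that add atoms: none
Why: IBX oxidation of the secondary 7β-carbinol of the 1,2-diol gives the α-hydroxy ketone without glycol cleavage under neutral conditions, the tertiary C8 carbinol being unable to oxidise and the quaternary C8 unable to epimerise.

**Compound list**

1 | (+)-sclareolide | CC1(C)CCC[C@@]2(C)[C@H]1CC[C@@]1(C)OC(=O)C[C@H]21 | starting material
2 | 13,14,15,16-tetranorlabd-8-en-12-oic acid | CC1(C)CCC[C@@]2(C)[C@H]1CCC(C)=C2CC(=O)O | intermediate (not isolated)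
3 | methyl 13,14,15,16-tetranorlabd-8-en-12-oate | CC1(C)CCC[C@@]2(C)[C@H]1CCC(C)=C2CC(=O)OC | intermediate
4 | 13,14,15,16-tetranorlabd-8-en-12-ol | CC1(C)CCC[C@@]2(C)[C@H]1CCC(C)=C2CCO | intermediate
5 | 12-iodo-13,14,15,16-tetranorlabd-8-ene | CC1(C)CCC[C@@]2(C)[C@H]1CCC(C)=C2CCI | intermediate
6 | 3-bromobut-3-en-1-ol | C=C(Br)CCO | starting material
7 | (13,14,15,16-tetranorlabd-8-en-12-yl)lithium | CC1(C)CCC[C@@]2(C)[C@H]1CCC(C)=C2CC[Li] | intermediate (not isolated)
8 | lithium B-methoxy-B-(13,14,15,16-tetranorlabd-8-en-12-yl)-9-borabicyclo[3.3.1]nonanuide | CC1(C)CCC[C@@]2(C)[C@H]1CCC(C)=C2CC[B-]1(OC)C2CCCC1CCC2.[Li+] | intermediate (not isolated)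
9 | labda-8,13(16)-dien-15-ol | CC1(C)CCC[C@@]2(C)[C@H]1CCC(C)=C2CCC(=C)CCO | intermediate
10 | (13R)-13,16-epoxylabd-8-en-15-ol | CC1(C)CCC[C@@]2(C)[C@H]1CCC(C)=C2CC[C@@]1(CCO)CO1 | intermediate
11 | (13R)-15-(tert-butyldiphenylsilyloxy)-13,16-epoxylabd-8-ene | CC1(C)CCC[C@@]2(C)[C@H]1CCC(C)=C2CC[C@@]1(CCO[Si](c2ccccc2)(c2ccccc2)C(C)(C)C)CO1 | intermediate
12 | (13R)-15-(tert-butyldiphenylsilyloxy)-13,16-epoxylabd-8-en-7-one | CC1(C)CCC[C@@]2(C)[C@H]1CC(=O)C(C)=C2CC[C@@]1(CCO[Si](c2ccccc2)(c2ccccc2)C(C)(C)C)CO1 | intermediate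
13 | (13R)-15-(tert-butyldiphenylsilyloxy)-13,16-epoxylabd-8-en-7β-ol | CC1(C)CCC[C@@]2(C)[C@H]1C[C@H](O)C(C)=C2CC[C@@]1(CCO[Si](c2ccccc2)(c2ccccc2)C(C)(C)C)CO1 | intermediate
14 | di-tert-butyl dicarbonate | CC(C)(C)OC(=O)OC(=O)OC(C)(C)C | starting material
15 | (13R)-7β-(tert-butoxycarbonyloxy)-15-(tert-butyldiphenylsilyloxy)-13,16-epoxylabd-8-ene | CC1(C)CCC[C@@]2(C)[C@H]1C[C@H](OC(=O)OC(C)(C)C)C(C)=C2CC[C@@]1(CCO[Si](c2ccccc2)(c2ccccc2)C(C)(C)C)CO1 | intermediate
16 | (13R)-7β-(tert-butoxycarbonyloxy)-15-(tert-butyldiphenylsilyloxy)-8α,9α:13,16-diepoxylabdane | CC1(C)CCC[C@@]2(C)[C@H]1C[C@H](OC(=O)OC(C)(C)C)[C@@]3(C)O[C@@]23CC[C@@]1(CCO[Si](c2ccccc2)(c2ccccc2)C(C)(C)C)CO1 | intermediate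
17 | spiro epoxonium ion (O bonded to C8, C9 and C13; O16 as trifluoroborate alkoxide) | CC1(C)CCC[C@@]2(C)[C@H]1C[C@H](OC(=O)OC(C)(C)C)[C@@]3(C)[O+]4[C@@]23CC[C@]4(CCO[Si](c2ccccc2)(c2ccccc2)C(C)(C)C)CO[B-](F)(F)F | intermediate (not isolated)
18 | 2-tert-butoxy-1,3-dioxolan-2-ylium ion fused at C7–C8 (ring C closed; O16 as trifluoroborate alkoxide) | CC1(C)CCC[C@@]2(C)[C@H]1C[C@@H]3OC(OC(C)(C)C)=[O+][C@]3(C)[C@]21CC[C@@](CO[B-](F)(F)F)(CCO[Si](c2ccccc2)(c2ccccc2)C(C)(C)C)O1 | intermediate (not isolated)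
19 | (13S)-15-(tert-butyldiphenylsilyloxy)-9α,13-epoxy-16-hydroxylabdane-7β,8β-diyl carbonate | CC1(C)CCC[C@@]2(C)[C@H]1C[C@@H]3OC(=O)O[C@]3(C)[C@]21CC[C@@](CO)(CCO[Si](c2ccccc2)(c2ccccc2)C(C)(C)C)O1 | intermediate
20 | (13S)-9α,13-epoxy-15,16-dihydroxylabdane-7β,8β-diyl carbonate | CC1(C)CCC[C@@]2(C)[C@H]1C[C@@H]3OC(=O)O[C@]3(C)[C@]21CC[C@@](CO)(CCO)O1 | intermediate
21 | (13S)-9α,13-epoxy-16-hydroxy-15-oxolabdane-7β,8β-diyl carbonate | CC1(C)CCC[C@@]2(C)[C@H]1C[C@@H]3OC(=O)O[C@]3(C)[C@]21CC[C@@](CO)(CC=O)O1 | intermediate (not isolated)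
22 | 15,16-lactol of 21 (C15 epimers) | CC1(C)CCC[C@@]2(C)[C@H]1C[C@@H]3OC(=O)O[C@]3(C)[C@]21CC[C@]2(COC(O)C2)O1 | intermediate (not isolated)
23 | (13S)-7β,8β-carbonyldioxy-9α,13-epoxylabdan-15,16-olide | CC1(C)CCC[C@@]2(C)[C@H]1C[C@@H]3OC(=O)O[C@]3(C)[C@]21CC[C@]2(COC(=O)C2)O1 | intermediate
24 | lithium (13S)-9α,13-epoxy-7β,8β,16-trihydroxylabdan-15-oate | CC1(C)CCC[C@@]2(C)[C@H]1C[C@H](O)[C@](C)(O)[C@]21CC[C@@](CO)(CC(=O)[O-])O1.[Li+] | intermediate (not isolated)
25 | (13S)-9α,13-epoxy-7β,8β-dihydroxylabdan-15,16-olide | CC1(C)CCC[C@@]2(C)[C@H]1C[C@H](O)[C@](C)(O)[C@]21CC[C@]2(COC(=O)C2)O1 | intermediate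
26 | (13S)-9α,13-epoxy-8β-hydroxy-7-oxolabdan-15,16-olide (CNP0208728.2) | CC1(C)CCC[C@@]2(C)[C@H]1CC(=O)[C@](C)(O)[C@]21CC[C@]2(COC(=O)C2)O1 | target

**Step count**

Total: 15 steps. Longest linear sequence: 15 steps (1 → 26).

**Steps most likely to fail**

Step 11 (proposed new method). The activated tetrasubstituted epoxide may ionise towards C9 and rearrange by shift of methyl C20 or by ring contraction, the side-chain epoxide may rearrange to an aldehyde by hydride shift, or the tert-butyl group may be lost before the C8–O8 bond forms. The fallback separates the two ring closures and uses known reactions only; it sets out from 9 and returns at 20.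
- 9 is silylated (TBDPSCl, imidazole) to 15-(tert-butyldiphenylsilyloxy)labda-8,13(16)-diene F1.
- Oxidation with CrO3–3,5-dimethylpyrazole gives the enone F2, and Luche reduction gives the 7β-alcohol F3.
- Boc2O with 1-methylimidazole gives the tert-butyl carbonate F4.
- One equivalent of mCPBA at −20 °C, which should take the tetrasubstituted ring olefin ahead of the 1,1-disubstituted side-chain olefin, gives the 8α,9α-epoxide F5.
- BF3·OEt2 then effects the known two-component opening of an epoxide by a neighbouring tert-butyl carbonate, giving the 9α-hydroxy 7β,8β-carbonate F6.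
- HF·pyridine frees the C15 alcohol to give the diol F7.
- The Hf(OtBu)4–bishydroxamic acid epoxidation with cumene hydroperoxide, directed by the C15 hydroxyl, gives the 13R epoxide F8.
- Camphorsulfonic acid in CH2Cl2 closes ring C by 5-exo attack of the 9α-hydroxyl on C13 with inversion, which gives 20.

Step 5. Facial selectivity at C13 may be poor, because the two olefin substituents are both CH2CH2 chains, and the Lewis-acidic catalyst may open the epoxy alcohol. The fallback sets C13 by an allylic instead of a homoallylic directing group and adds C15 afterwards; it sets out from 5 and returns at 10.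
- 5 is coupled under the conditions of step 4 with commercial 2-bromoprop-2-en-1-ol (C=C(Br)CO) to give 15-norlabda-8,13(16)-dien-14-ol F9.
- Sharpless asymmetric epoxidation (Ti(OiPr)4, D-(−)-diethyl tartrate, t-BuOOH, 4 Å MS, CH2Cl2, −20 °C; the tartrate antipode that the Sharpless face rule assigns to this configuration) gives the epoxy alcohol F10.
- Parikh–Doering oxidation gives the epoxy aldehyde F11, which has no α-hydrogen and so cannot epimerise.
- Wittig methylenation (Ph3P=CH2) gives the vinyl epoxide F12.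
- Hydroboration of the vinyl group with 9-BBN, which leaves the tetrasubstituted olefin alone, and oxidation with NaBO3·4H2O give 10.

Step 7. Oxidation may take place at C11 or C17, may run on to a 7,11-dione, or chromium species may open the side-chain epoxide. The fallback moves the oxidation to an early, robust intermediate before the side chain exists; it sets out from 4 and returns at 12.
- 4 is acetylated (Ac2O, pyridine) to 13,14,15,16-tetranorlabd-8-en-12-yl acetate F13.
- Chromate oxidation (Na2CrO4, NaOAc, AcOH–Ac2O) gives the 7-oxo acetate F14.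
- K2CO3 in MeOH gives the hydroxy enone F15, and I2, PPh3 and imidazole give the iodo enone F16.
- Insertion of Zn dust in the presence of LiCl, which tolerates the ketone, gives the alkylzinc iodide F17.
- Negishi coupling with 6 (Pd(OAc)2, SPhos, slow addition of the zinc reagent so that the free hydroxyl is tolerated) gives 15-hydroxylabda-8,13(16)-dien-7-one F18.
- The directed epoxidation of step 5, which leaves the electron-poor enone alone, gives the epoxy alcohol F19, and silylation as in step 6 gives 12.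

**Further compounds**

F1 | step 11 | 15-(tert-butyldiphenylsilyloxy)labda-8,13(16)-diene | CC1(C)CCC[C@@]2(C)[C@H]1CCC(C)=C2CCC(=C)CCO[Si](c1ccccc1)(c1ccccc1)C(C)(C)C
F2 | step 11 | 15-(tert-butyldiphenylsilyloxy)labda-8,13(16)-dien-7-one | CC1(C)CCC[C@@]2(C)[C@H]1CC(=O)C(C)=C2CCC(=C)CCO[Si](c1ccccc1)(c1ccccc1)C(C)(C)C
F3 | step 11 | 15-(tert-butyldiphenylsilyloxy)labda-8,13(16)-dien-7β-ol | CC1(C)CCC[C@@]2(C)[C@H]1C[C@H](O)C(C)=C2CCC(=C)CCO[Si](c1ccccc1)(c1ccccc1)C(C)(C)C
F4 | step 11 | 7β-(tert-butoxycarbonyloxy)-15-(tert-butyldiphenylsilyloxy)labda-8,13(16)-diene | CC1(C)CCC[C@@]2(C)[C@H]1C[C@H](OC(=O)OC(C)(C)C)C(C)=C2CCC(=C)CCO[Si](c1ccccc1)(c1ccccc1)C(C)(C)C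
F5 | step 11 | 7β-(tert-butoxycarbonyloxy)-15-(tert-butyldiphenylsilyloxy)-8α,9α-epoxylabd-13(16)-ene | CC1(C)CCC[C@@]2(C)[C@H]1C[C@H](OC(=O)OC(C)(C)C)[C@@]3(C)O[C@@]23CCC(=C)CCO[Si](c1ccccc1)(c1ccccc1)C(C)(C)C
F6 | step 11 | 15-(tert-butyldiphenylsilyloxy)-9α-hydroxylabd-13(16)-ene-7β,8β-diyl carbonate | CC1(C)CCC[C@@]2(C)[C@H]1C[C@@H]3OC(=O)O[C@]3(C)[C@]2(O)CCC(=C)CCO[Si](c1ccccc1)(c1ccccc1)C(C)(C)C
F7 | step 11 | 9α,15-dihydroxylabd-13(16)-ene-7β,8β-diyl carbonate | CC1(C)CCC[C@@]2(C)[C@H]1C[C@@H]3OC(=O)O[C@]3(C)[C@]2(O)CCC(=C)CCO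
F8 | step 11 | (13R)-13,16-epoxy-9α,15-dihydroxylabdane-7β,8β-diyl carbonate | CC1(C)CCC[C@@]2(C)[C@H]1C[C@@H]3OC(=O)O[C@]3(C)[C@]2(O)CC[C@@]1(CCO)CO1
F9 | step 5 | 15-norlabda-8,13(16)-dien-14-ol | CC1(C)CCC[C@@]2(C)[C@H]1CCC(C)=C2CCC(=C)CO
F10 | step 5 | (13R)-13,16-epoxy-15-norlabd-8-en-14-ol | CC1(C)CCC[C@@]2(C)[C@H]1CCC(C)=C2CC[C@@]1(CO)CO1
F11 | step 5 | 13,16-epoxy-15-norlabd-8-en-14-al (C13 as in F10) | CC1(C)CCC[C@@]2(C)[C@H]1CCC(C)=C2CC[C@@]1(C=O)CO1
F12 | step 5 | (13R)-13,16-epoxylabda-8,14-diene | CC1(C)CCC[C@@]2(C)[C@H]1CCC(C)=C2CC[C@@]1(C=C)CO1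
F13 | step 7 | 13,14,15,16-tetranorlabd-8-en-12-yl acetate | CC1(C)CCC[C@@]2(C)[C@H]1CCC(C)=C2CCOC(C)=O
F14 | step 7 | 7-oxo-13,14,15,16-tetranorlabd-8-en-12-yl acetate | CC1(C)CCC[C@@]2(C)[C@H]1CC(=O)C(C)=C2CCOC(C)=O
F15 | step 7 | 12-hydroxy-13,14,15,16-tetranorlabd-8-en-7-one | CC1(C)CCC[C@@]2(C)[C@H]1CC(=O)C(C)=C2CCO
F16 | step 7 | 12-iodo-13,14,15,16-tetranorlabd-8-en-7-one | CC1(C)CCC[C@@]2(C)[C@H]1CC(=O)C(C)=C2CCI
F17 | step 7 | (7-oxo-13,14,15,16-tetranorlabd-8-en-12-yl)zinc iodide | CC1(C)CCC[C@@]2(C)[C@H]1CC(=O)C(C)=C2CC[Zn]I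
F18 | step 7 | 15-hydroxylabda-8,13(16)-dien-7-one | CC1(C)CCC[C@@]2(C)[C@H]1CC(=O)C(C)=C2CCC(=C)CCO
F19 | step 7 | (13R)-13,16-epoxy-15-hydroxylabd-8-en-7-one | CC1(C)CCC[C@@]2(C)[C@H]1CC(=O)C(C)=C2CC[C@@]1(CCO)CO1
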